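The cyclohexenone ring (C1 ketone, C2=C3–OMe, C4 ketal, C5 methylene, C6 allyl carbon) is disconnected at C3–C4 and C5–C6. The key step exploits its 1,3-dioxygenated C1–C3 unit, which maps onto a 1,1-dimethoxy-3-silyloxy diene carrying the allyl group at the future C6. The C4 ketal carbon maps onto a chelating 2-methoxyacrylate whose carboxyl is later exchanged for the second oxygen. One copper–bis(oxazoline)-catalysed (4+2) cycloaddition closes the carbocycle, sets C6 and delivers oxygen at C1, C3 and C4. The precursors are a (Z)-silyl dienol ether of an acyl ketene acetal and an acid-labile 2-methoxyacrylate ester.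

Key step: step 4

Remarks on the chemistry (atom labels C1–C6 always refer to the ring numbering above):
- The target is (4R,6R): the aryloxy group is trans to the C6 allyl group and the C4 methoxy group is cis to it.
- Design choice: the acrylate carries a 4-methoxybenzyl ester, so that acid frees the carboxyl in the same operation that unmasks the enone. No base-mediated ester hydrolysis is then needed next to the epimerisable C6 centre and the base-labile vinylogous ester.
- Assumption: the sense of induction is taken from a square-planar chelate model, which points to the (R,R)-ligand for attack on the acrylate face that leads to (6R). If the adduct proves antipodal, the (S,S)-ligand is used with nothing else changed.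
- Assumption: C4 of the target is set under substrate control in the last step, the C6 allyl group being the only directing element.

Step 1
Reactants: 1 pent-4-enoyl chloride; 2 1,1-dimethoxyethene
Product: 3 1,1-dimethoxyhepta-1,6-dien-3-one
Conditions: 2 (2.2 equiv), Et2O, 0 °C to rt
Reagents that add atoms: none
Why: C-acylation of a ketene acetal by an acid chloride: the nucleophilic CH2 of 2 attacks 1, and loss of HCl from the adduct (taken up by the second equivalent of 2, which ends as methyl acetate and chloromethane) should give the push–pull enone without an amine base that could turn 1 into a ketene.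

Step 2
Reactants: 3 1,1-dimethoxyhepta-1,6-dien-3-one
Product: 4 (3Z)-3-(tert-butyldimethylsilyloxy)-1,1-dimethoxyhepta-1,3,6-triene
Conditions: tBuMe2SiOTf, Et3N, Et2O, 0 °C
Reagents that add atoms: tert-butyldimethylsilyl trifluoromethanesulfonate, CC(C)(C)[Si](C)(C)OS(=O)(=O)C(F)(F)F
Why: Soft enolisation (silyl triflate with a tertiary amine): O-silylation of the electron-rich carbonyl and loss of the only enolisable proton should give the silyl dienol ether, the Z geometry (allyl-bearing carbon trans to the dimethoxyvinyl group) being favoured by allylic strain.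

Step 3
Reactants: 5 methyl 2-methoxyacrylate; 6 4-methoxybenzyl alcohol
Product: 7 4-methoxybenzyl 2-methoxyacrylate
Conditions: Ti(OiPr)4 (5 mol %), BHT (trace), toluene, reflux, MeOH removed (4 Å MS in a Soxhlet thimble)
Reagents that add atoms: none
Why: Titanate-catalysed transesterification of an acrylate with a primary benzylic alcohol, driven by removal of methanol, with the radical inhibitor suppressing polymerisation.

Step 4
Reactants: 4 (3Z)-3-(tert-butyldimethylsilyloxy)-1,1-dimethoxyhepta-1,3,6-triene; 7 4-methoxybenzyl 2-methoxyacrylate
Product: 8 4-methoxybenzyl (1R,5R)-5-allyl-4-(tert-butyldimethylsilyloxy)-1,2,2-trimethoxycyclohex-3-ene-1-carboxylate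
Conditions: Cu(OTf)2 (10 mol %), (R,R)-tBu-box [2,2′-(propane-2,2-diyl)bis((4R)-4-tert-butyl-4,5-dihydrooxazole)] (11 mol %), 4 Å MS, CH2Cl2, −78 to −40 °C
Reagents that add atoms: none
Why: Proposed new method: the ester carbonyl and the α-methoxy oxygen of 7 form a five-membered chelate on the square-planar divalent copper–bis(oxazoline) complex, which activates the alkene and exposes one of its faces; the diene terminus that becomes C6, the most nucleophilic carbon of 4 because both the silyloxy and the ketene-acetal oxygens push towards it, adds to the acrylate CH2 (C5–C6 bond), and the copper-bound ester enolate then collapses onto the dimethoxycarbenium carbon (C3–C4 bond). The closest known reactions are thermal and Lewis-acid cycloadditions of 1,1-dialkoxy-3-silyloxybutadienes with acrylates and copper–bis(oxazoline)-catalysed Diels–Alder and Mukaiyama–Michael additions to two-point-binding acceptors. The six-membered carbocycle is closed in a strongly asynchronous (4+2) event whose second bond forms by 6-(enolexo)-exo-trig attack of the enolate carbon on the oxocarbenium carbon. C6 is set by the ligand-controlled face of the bound acrylate, relayed through an ester-endo arrangement in which the (Z)-enol silane keeps the allyl group outside; the ester-bearing carbon C4 follows from the same acrylate face and is erased later. The step needs regio-, endo- and enantioselectivity: the first comes from the matched polarisation of the partners, the second from the compact chelate that holds the carbenium terminus over the enolate, and the bulky silyl group disfavours silyl transfer that would stop at an open-chain Michael adduct.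

Step 5
Reactants: 8 4-methoxybenzyl (1R,5R)-5-allyl-4-(tert-butyldimethylsilyloxy)-1,2,2-trimethoxycyclohex-3-ene-1-carboxylate
Product: 10 (1R,5R)-5-allyl-1,2-dimethoxy-4-oxocyclohex-2-ene-1-carboxylic acid, via enone 4-methoxybenzyl ester 9 (not isolated)
Conditions: CF3CO2H (10 vol %), anisole (10 equiv), CH2Cl2, 0 °C; cold NaHCO3 extraction, re-acidification
Reagents that add atoms: none
Why: Acid unmasking as for other 1-alkoxy-3-silyloxydiene cycloadducts (ionisation of the allylic ketal, loss of methanol and desilylation to the β-methoxy enone) together with SN1-type cleavage of the 4-methoxybenzyl ester, the benzylic cation being trapped by anisole; no base is present, so C6 next to the new ketone should keep its configuration.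

Step 6
Reactants: 10 (1R,5R)-5-allyl-1,2-dimethoxy-4-oxocyclohex-2-ene-1-carboxylic acid
Product: 11 (6R)-6-allyl-3,4,4-trimethoxycyclohex-2-en-1-one
Conditions: graphite anode, Pt cathode, undivided cell, MeOH, 2,4,6-collidine (0.3 equiv), constant current (about 2.5 F/mol), 0 °C
Reagents that add atoms: methanol, CO
Why: Hofer–Moest (non-Kolbe) anodic decarboxylation: the carboxylate loses an electron and CO2, the α-methoxy radical is oxidised on graphite to the methoxy-oxocarbenium ion and captured by methanol as the dimethyl ketal, which removes the C4 stereocentre and leaves C6 untouched.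

Step 7
Reactants: 12 3,4-dimethoxyphenol; 13 allyl bromide
Product: 14 4-(allyloxy)-1,2-dimethoxybenzene
Conditions: K2CO3, acetone, reflux
Reagents that add atoms: none
Why: Williamson ether synthesis: the phenoxide displaces bromide from the allyl halide (SN2) under conditions where C-allylation is negligible.

Step 8
Reactants: 14 4-(allyloxy)-1,2-dimethoxybenzene
Product: 16 2-allyl-4,5-dimethoxyphenol, via ortho-dienone 15 (not isolated)
Conditions: PhNEt2, 190 °C
Reagents that add atoms: none
Why: Aromatic Claisen rearrangement ([3,3]-sigmatropic shift, then tautomerisation): migration should go to the free ortho position remote from the meta-methoxy group, which is less hindered and electronically preferred, giving the 2-allyl-4,5-dimethoxy pattern.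

Step 9
Reactants: 11 (6R)-6-allyl-3,4,4-trimethoxycyclohex-2-en-1-one; 16 2-allyl-4,5-dimethoxyphenol
Product: 18 (4R,6R)-4-(2-allyl-4,5-dimethoxyphenoxy)-6-allyl-3,4-dimethoxycyclohex-2-en-1-one, via aryl trimethylsilyl ether 17 (not isolated)
Conditions: 16 (1.5 equiv), Me3SiN=C(Me)OSiMe3 (BSA, 1.6 equiv), CH2Cl2, rt; then 11, Me3SiOTf (0.2 equiv), 4 Å MS, −78 to −40 °C; Et3N quench
Reagents that add atoms: none
Why: Silyl triflate-catalysed transketalisation with a silyl ether (a glycosylation-like exchange): Me3SiOTf ionises one C4 methoxy group, the methoxy-oxocarbenium ion is captured at oxygen by the aryl silyl ether with release of MeOSiMe3, and the aryloxy group should enter pseudo-axially, trans to the pseudo-equatorial C6 allyl group, which is the (4R) arrangement and also the one expected at equilibrium because the better acceptor C–OAr bond sits axial.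

Compound list
1 | pent-4-enoyl chloride | C=CCCC(=O)Cl | starting material
2 | 1,1-dimethoxyethene | C=C(OC)OC | starting material
3 | 1,1-dimethoxyhepta-1,6-dien-3-one | COC(OC)=CC(=O)CCC=C | intermediate
4 | (3Z)-3-(tert-butyldimethylsilyloxy)-1,1-dimethoxyhepta-1,3,6-triene | COC(OC)=C/C(O[Si](C)(C)C(C)(C)C)=C/CC=C | intermediate
5 | methyl 2-methoxyacrylate | C=C(OC)C(=O)OC | starting material
6 | 4-methoxybenzyl alcohol | COc1ccc(CO)cc1 | starting material
7 | 4-methoxybenzyl 2-methoxyacrylate | C=C(OC)C(=O)OCc1ccc(OC)cc1 | intermediate
8 | 4-methoxybenzyl (1R,5R)-5-allyl-4-(tert-butyldimethylsilyloxy)-1,2,2-trimethoxycyclohex-3-ene-1-carboxylate (allyl cis to the ester) | C=CC[C@@H]1C[C@](OC)(C(=O)OCc2ccc(OC)cc2)C(OC)(OC)C=C1O[Si](C)(C)C(C)(C)C | intermediate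
9 | 4-methoxybenzyl (1R,5R)-5-allyl-1,2-dimethoxy-4-oxocyclohex-2-ene-1-carboxylate | C=CC[C@@H]1C[C@](OC)(C(=O)OCc2ccc(OC)cc2)C(OC)=CC1=O | intermediate (not isolated)
10 | (1R,5R)-5-allyl-1,2-dimethoxy-4-oxocyclohex-2-ene-1-carboxylic acid | C=CC[C@@H]1C[C@](OC)(C(=O)O)C(OC)=CC1=O | intermediate
11 | (6R)-6-allyl-3,4,4-trimethoxycyclohex-2-en-1-one | C=CC[C@@H]1CC(OC)(OC)C(OC)=CC1=O | intermediate
12 | 3,4-dimethoxyphenol | COc1ccc(O)cc1OC | starting material
13 | allyl bromide | C=CCBr | starting material
14 | 4-(allyloxy)-1,2-dimethoxybenzene | C=CCOc1ccc(OC)c(OC)c1 | intermediate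
15 | 6-allyl-3,4-dimethoxycyclohexa-2,4-dien-1-one (transient, racemic) | C=CCC1C=C(OC)C(OC)=CC1=O | intermediate (not isolated)
16 | 2-allyl-4,5-dimethoxyphenol | C=CCc1cc(OC)c(OC)cc1O | intermediate
17 | (2-allyl-4,5-dimethoxyphenoxy)trimethylsilane | C=CCc1cc(OC)c(OC)cc1O[Si](C)(C)C | intermediate (not isolated)
18 | (4R,6R)-4-(2-allyl-4,5-dimethoxyphenoxy)-6-allyl-3,4-dimethoxycyclohex-2-en-1-one | C=CCc1cc(OC)c(OC)cc1O[C@]1(OC)C[C@@H](CC=C)C(=O)C=C1OC | target

Total step count: 9. Longest linear sequence: 6 steps (steps 1, 2, 4, 5, 6, 9).

Steps most likely to fail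

Step 4 (proposed new method). The facial discrimination at the diene terminus may be weak or of the wrong sense. The ester-endo preference may erode, so that the minor diastereomer carries the opposite C6 configuration; it is removed on Et3N-deactivated silica before step 5. Silyl transfer may divert the intermediate into an open-chain Michael adduct. Fallback with known chemistry: setting out from 4 and 7, the two components are heated without catalyst (toluene, 100 °C, trace of BHT), the established thermal mode of 1,1-dialkoxy-3-silyloxydienes with acrylates. This should give racemic 4-methoxybenzyl (1RS,5RS)-5-allyl-4-(tert-butyldimethylsilyloxy)-1,2,2-trimethoxycyclohex-3-ene-1-carboxylate F1. The acid treatment of step 5 then leads through racemic 4-methoxybenzyl (1RS,5RS)-5-allyl-1,2-dimethoxy-4-oxocyclohex-2-ene-1-carboxylate F2 to racemic (1RS,5RS)-5-allyl-1,2-dimethoxy-4-oxocyclohex-2-ene-1-carboxylic acid F3. Classical resolution by crystallisation of the 1-phenylethylammonium (1R,5R)-5-allyl-1,2-dimethoxy-4-oxocyclohex-2-ene-1-carboxylate salt F4 (the amine is used as the enantiomer that gives the less soluble salt of the wanted acid) and cold acidification bring the route back at 10.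

Step 9. The C4 oxocarbenium ion may lose a proton from C5 and the dienone then tautomerises irreversibly to the aromatic phenol. The electron-rich arene may be alkylated on carbon. The aryloxy group may enter on the wrong face at C4. Fallback: setting out from 11, exchange with PhSSiMe3 and catalytic Me3SiOTf (CH2Cl2, −78 °C) should give the mixed O,S-ketal (6R)-6-allyl-3,4-dimethoxy-4-(phenylsulfanyl)cyclohex-2-en-1-one F5 (mixture at C4). This is activated irreversibly with MeOTf in the presence of 2,6-di-tert-butyl-4-methylpyridine and phenol 16 (4 Å MS, CH2Cl2, −78 to −20 °C), as in aryl glycoside synthesis from thioglycosides, and comes back at 18. The medium stays buffered and the product cannot re-ionise, so the kinetic, pseudo-axial mode of attack is preserved.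

Step 6. Over-oxidation at the anode, radical coupling instead of further oxidation, or base-induced epimerisation at C6 near the end of the electrolysis may intervene. Fallback: setting out from 10, oxidative decarboxylation with Pb(OAc)4 (benzene–pyridine, 0 °C to rt), a known reaction of α-alkoxy acids, should give (5R)-5-allyl-1,2-dimethoxy-4-oxocyclohex-2-en-1-yl acetate F6 (mixture at the acetoxy carbon). Exchange of acetate for methoxide (MeOH, pyridinium p-toluenesulfonate, 0 °C) comes back at 11.

Further compounds
F1 | step 4 | racemic 4-methoxybenzyl (1RS,5RS)-5-allyl-4-(tert-butyldimethylsilyloxy)-1,2,2-trimethoxycyclohex-3-ene-1-carboxylate (allyl cis to the ester) | C=CCC1CC(OC)(C(=O)OCc2ccc(OC)cc2)C(OC)(OC)C=C1O[Si](C)(C)C(C)(C)C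
F2 | step 4 | racemic 4-methoxybenzyl (1RS,5RS)-5-allyl-1,2-dimethoxy-4-oxocyclohex-2-ene-1-carboxylate | C=CCC1CC(OC)(C(=O)OCc2ccc(OC)cc2)C(OC)=CC1=O
F3 | step 4 | racemic (1RS,5RS)-5-allyl-1,2-dimethoxy-4-oxocyclohex-2-ene-1-carboxylic acid | C=CCC1CC(OC)(C(=O)O)C(OC)=CC1=O
F4 | step 4 | 1-phenylethylammonium (1R,5R)-5-allyl-1,2-dimethoxy-4-oxocyclohex-2-ene-1-carboxylate (one amine enantiomer, its stereocentre left unspecified in the SMILES) | C=CC[C@@H]1C[C@](OC)(C(=O)[O-])C(OC)=CC1=O.CC([NH3+])c1ccccc1
F5 | step 9 | (6R)-6-allyl-3,4-dimethoxy-4-(phenylsulfanyl)cyclohex-2-en-1-one (mixture at C4) | C=CC[C@@H]1CC(OC)(Sc2ccccc2)C(OC)=CC1=O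
F6 | step 6 | (5R)-5-allyl-1,2-dimethoxy-4-oxocyclohex-2-en-1-yl acetate (mixture at the acetoxy carbon) | CC(=O)OC1(OC)C[C@@H](CC=C)C(=O)C=C1OC
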